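## Analysis of the target

Locants without primes refer to unit 1, the 5,7-dihydroxyflavone. Double-primed locants refer to unit 2, the 5-hydroxy-7-methoxyflavone.

- Compound 19 consists of two 2-(4-methoxyphenyl)chromen-4-one units joined by one bond between C6 and C8''.
- It has no stereocentre. The only stereogenic element is the C6–C8'' axis, which is flanked by four ortho oxygen substituents (5-OH and 7-OH on one side, 7''-OMe and O1'' on the other) and carries no descriptor.
- Several groups are sensitive. There are two peri-chelated 5-hydroxy-4-ketone pairs and three aryl methyl ethers that must survive any dealkylation. There are also two chromone enones that accept nucleophiles at C2 and can be metallated at C3.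
- Acid can open and reclose ring C (Wessely–Moser rearrangement), which lets a 6-substituted 5,7-dihydroxyflavone drift to its 8-substituted isomer.
- The synthesis is hard for three reasons. The biaryl bond is tetra-ortho-substituted and links two electron-rich rings. It must sit at C6 and not at C8 of unit 1. The oxygen pattern differs between the halves, with a free 7-OH in unit 1 and a 7''-OMe in unit 2.
- The strategy rests on ring A of unit 1 (C4a, C5, C6, C7, C8, C8a). Together with the acyl carbon C4 it is an acylphloroglucinol. That makes it the aromatised form of the linear chain aryl–C2=C3–C4(=O)–C4a–C8a(=O)–C8–C7(=O)–C6–C5(=O)X.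
- In that chain C6 is only the alpha carbon of a carboxylic acid derivative. Unit 2 can therefore enter as an 8-flavonylacetic ester, and the hindered aryl–aryl bond exists as an easily made C(sp2)–C(sp3) bond before ring A is formed.

## Retrosynthetic reasoning

**19 to 18.** The last bond cut is the O–CH3 bond at O5''. Of the four methyl ethers of 18 it is the only one peri to a chromone carbonyl, so a chelating boron Lewis acid can single it out. Keeping it in place until the end leaves unit 2 without acidic protons during all the enolate chemistry. The forward step must spare the 7''-, 4'- and 4'''-ethers.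

**18 to 16 (through 17).** Ring C of unit 1 is opened at O1–C2 and the two hydrogens at C2 and C3 are restored, which gives chalcone 16. Cutting here, and not at C2–aryl or C4–C4a, keeps the whole C4–C3–C2–aryl chain on ring A, so nothing has to be added after aromatisation. The forward reaction has to close through the oxygen on C8a, which is para to the biaryl bond, and not through the oxygen on C5. Only then does the interflavone bond end up at C6.

**16 to 14 (through 15).** Ring A is cut at C4a–C5. This unfolds the phloroglucinol into triketo ester 15, whose stable storage form is the 4-hydroxypyran-2-one 14 (a lactone between C5 and the C8a enol oxygen).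

- This cut is preferred because it is the only one that turns the biaryl carbon C6 into an sp3 carbon next to an ester.
- It also releases all three phenolic oxygens free, exactly as unit 1 requires.
- One ring and one skeletal bond are gained, and no aryl–aryl coupling is needed.
- The forward step must open the lactone and direct the C4a carbanion onto C5 under chelation by a magnesium alkoxide. This has to outpace aldol closure and relactonisation.

**14 to 10 and 12 (through 13).** The C4–C4a bond is cut.

- C4a is the 6-methyl carbon of pyranone 10 and becomes nucleophilic in dianion 13.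
- C4 arrives as the carbonyl of Weinreb amide 12, made in one step from ester 11.
- Ester 11 could acylate directly, but the more acidic product would then consume further base. An excess of strong amide base endangers C3'' of the flavone. The stable tetrahedral adduct of 12 removes that need.

**10 to 6 and 7 (through 8 and 9).** The pyranone is cut at C6–C7 and at the lactone O–C5 bond.

- This separates a two-carbon piece, C6 and C5 of the arylacetic ester, from a four-carbon acetoacetyl piece.
- A metal enolate of 5 and dioxinone 7 would mainly exchange protons, since the methyl group of 7 is about as acidic as 5.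
- The ester is therefore used as its neutral silyl ketene acetal 6, and 7 is used thermally as the source of acetylketene 8. Both bonds then form in one cycloaddition.

**6 to 5 to 3 and 4.** The C8''–CH2 bond is cut. The partner on carbon is the small zinc enolate 4, so the coupling at the crowded C8'' is an sp2–sp3 union and not a hindered biaryl synthesis. The neutral zinc reagent leaves the chromone untouched.

**3 to 2 to 1.** The C8''–I bond comes from electrophilic substitution of the fully methylated flavone 2, which reacts at C8''. Compound 2 is the permethyl ether of commercial 1. Unit 2 is thus bought complete, with ring B and ring C in place.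

## Alternatives that were turned down

**Alternative 1:**

- *Disconnection.* Ring A of unit 2 is the ring that gets built. It is divided into 3-ethoxycyclobutenone A1, which supplies C4a'', C5'', C6'' and the carbonyl carbon that becomes C7'', and the aryl siloxyalkyne A2, which supplies C8'' and C8a''. The aryl group of A2 is ring A of unit 1, with benzyl ethers on O5 and O7 and a methoxymethyl ether on the future O1.
- *Forward key step.* Heating opens A1 to a vinylketene, which adds [2+2] to the electron-rich triple bond of A2. The resulting vinylcyclobutenone opens again and closes by a 6π electrocyclisation to the biaryl phenol A3 (Danheiser-type benzannulation).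
- *In favour.* The biaryl bond is never made by coupling, and all oxygens emerge differentiated. There is a free hydroxyl on C7'' ready for methylation, a silyl ether on C8a'', an ethyl ether on C5'', and the acetal marking O1 on the other ring. Protecting groups thereby settle the 6-versus-8 question of unit 1. On this point the plan is stronger than the chosen one, which relies on a steric bias in step 9.
- *Against.*
  - A3 is only a biphenyl and contains no ring C, no ring B and no C2–C3–C4 carbon.
  - Two ring acylations, two chain extensions and two oxidative closures would have to follow.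
  - Several kinds of protecting group would need ordered removal, and an ethyl ether would have to be cleaved beside methyl ethers.
  - A2 is itself costly, because an ynol silyl ether on a di-ortho-alkoxyaryl group requires ester homologation.
  - The alkyne carbon that must attack the ketene is the shielded one, so ketene self-reaction would compete.
- *Comparison.* The chosen route buys unit 2 complete. Its key step delivers ring A with the full C4–C3–C2–aryl chain attached, and the target is two steps away afterwards.

**Alternative 2:**

- *Disconnection.* Both C2–aryl bonds are cut at once. This leaves the protected 6,8''-bichromone A4 and two equivalents of 4-methoxyphenylboronic acid A5.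
- *Forward key step.* A divalent palladium catalyst with an oxidant transfers the aryl group to C2 of each chromone by transmetallation, carbopalladation of C2=C3 and β-hydride elimination. The product is A6.
- *In favour.* The plan exploits the fact that both B rings are identical. It allows late variation. The position of the interflavone bond is fixed by the substitution pattern of the coupling partners, so no closure ambiguity arises, and on that point it is stronger than the chosen plan.
- *Against.*
  - The key step closes no ring and does not address the difficult bond. A4 still holds the tetra-ortho-oxygenated biaryl, which must come from cross-coupling two hindered, electron-rich chromones under basic conditions.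
  - 2-Unsubstituted chromones are the members of the family most easily opened at C2 by such bases.
  - The arylation must go to completion at two electronically different enones.
  - After syn carbopalladation of a cyclic enone, β-hydride elimination needs isomerisation through a palladium enolate. Protonation to the flavanone would therefore compete.
  - Debenzylation and 5''-demethylation are still required afterwards.
- *Comparison.* The chosen strategy replaces the biaryl coupling by an sp2–sp3 coupling with a small zinc enolate, and it uses its main step to create a ring.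

**Alternative 3:**

- *Disconnection.* Ring A of unit 1 is cut into the 2-aryl-3-silyloxycyclobutenone A7 and ethoxyacetylene A8. A7 carries protected unit 2 as its aryl group and supplies C6, C7, C8 and the carbonyl carbon that becomes C8a. A8 supplies C4a and C5.
- *Forward key step.* The same electrocyclic cascade as in alternative 1 gives phenol A9.
- *In favour.*
  - Unit 2 enters complete, as in the chosen plan.
  - The three oxygens of the new ring are differentiated, and the free hydroxyl sits on C8a, para to the biaryl bond. Closure of ring C would therefore be unambiguous, and here the plan is stronger than the chosen one.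
- *Against.*
  - A7 is the silyl enol ether of a cyclobutane-1,3-dione bearing a very hindered aryl group, and no short dependable access is apparent.
  - Its vinylketene carries that aryl group on the ketene α-carbon. The [2+2] step must therefore create a quaternary carbon next to a di-ortho-substituted ring.
  - A9 lacks C4, so ortho-acylation, aldol extension, closure and three different dealkylations must follow.
  - The acylation must occur on the ethoxy side. Otherwise the ethyl ether ends on O7, where it cannot be cleaved beside the methyl ethers.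
- *Comparison.* The chosen cyclisation forms the same ring with the acyl chain already attached and with no protecting group on unit 1. The price is the closure selectivity in step 9, for which a protecting-group remedy is given below.

Key step: step 8

Assumption: the target is drawn without a descriptor for the C6–C8'' axis, so 19 is prepared as the racemate of its atropisomers.

## Route

Step 1
Reactants: 1 acacetin (5,7-dihydroxy-2-(4-methoxyphenyl)chromen-4-one)
Product: 2 5,7-dimethoxy-2-(4-methoxyphenyl)chromen-4-one
Conditions: Me2SO4 (3 equiv), K2CO3, acetone, reflux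
Reagents that add atoms: dimethyl sulfate, COS(=O)(=O)OC
Why: Williamson O-methylation with excess reagent at reflux caps the acidic 7-hydroxyl quickly and the chelated 5-hydroxyl more slowly. A fully etherified unit 2 offers no acidic proton to the later amide bases, and the 5-O-methyl group is the one ether that can be removed selectively at the end.

Step 2
Reactants: 2 5,7-dimethoxy-2-(4-methoxyphenyl)chromen-4-one
Product: 3 8-iodo-5,7-dimethoxy-2-(4-methoxyphenyl)chromen-4-one
Conditions: N-iodosuccinimide (1.05 equiv), CF3CO2H (cat.), MeCN, 0 °C to rt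
Reagents that add atoms: N-iodosuccinimide, O=C1CCC(=O)N1I
Why: Electrophilic aromatic iodination; ring A with its two methoxy groups is by far the most nucleophilic ring, and in 5,7-dialkoxyflavones substitution goes to C8 because C6 is squeezed between two methoxy groups. Ring B is deactivated by conjugation with the chromone, and C3 needs oxidising iodination conditions that are not used here.

Step 3
Reactants: 3 8-iodo-5,7-dimethoxy-2-(4-methoxyphenyl)chromen-4-one; 4 (2-tert-butoxy-2-oxoethyl)zinc chloride, ClZnCH2CO2tBu
Product: 5 tert-butyl 2-[5,7-dimethoxy-2-(4-methoxyphenyl)-4-oxochromen-8-yl]acetate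
Conditions: 4 (2 equiv), Pd2(dba)3 (2.5 mol %), XPhos (2-dicyclohexylphosphino-2',4',6'-triisopropylbiphenyl, 10 mol %), THF, 65 °C
Reagents that add atoms: none
Why: Negishi-type coupling of a Reformatsky reagent with an aryl iodide, that is, palladium-catalysed alpha-arylation of an ester under neutral conditions. The zinc enolate is small and too mild to attack the vinylogous-ester carbonyl of the chromone, and the bulky biarylphosphine on zerovalent palladium is suited to oxidative addition and reductive elimination at di-ortho-substituted carbons.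

Step 4
Reactants: 5 tert-butyl 2-[5,7-dimethoxy-2-(4-methoxyphenyl)-4-oxochromen-8-yl]acetate
Product: 6 8-[2-tert-butoxy-2-(trimethylsilyloxy)ethenyl]-5,7-dimethoxy-2-(4-methoxyphenyl)chromen-4-one (silyl ketene acetal, double-bond geometry not controlled, used crude)
Conditions: LiN(SiMe3)2 (1.2 equiv), Me3SiCl (1.5 equiv), THF, −78 °C to rt; solvent change to toluene, filtration under argon
Reagents that add atoms: chlorotrimethylsilane, C[Si](C)(C)Cl
Why: Deprotonation of the benzylic ester CH2, the most acidic C–H bond of 5, and O-silylation of the lithium enolate give the silyl ketene acetal. LiN(SiMe3)2 is too weak to metallate C3 of the flavone, and the neutral nucleophile avoids the proton exchange that a metal enolate would undergo with 7.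

Step 5
Reactants: 6 8-[2-tert-butoxy-2-(trimethylsilyloxy)ethenyl]-5,7-dimethoxy-2-(4-methoxyphenyl)chromen-4-one; 7 2,2,6-trimethyl-1,3-dioxin-4-one
Product: 10 3-[5,7-dimethoxy-2-(4-methoxyphenyl)-4-oxochromen-8-yl]-4-hydroxy-6-methylpyran-2-one, via acetylketene 8 (not isolated), via dihydropyranone cycloadduct 9 (not isolated)
Conditions: 7 (3 equiv, slow addition), toluene, 110 °C; then CF3CO2H, (CF3CO)2O, CH2Cl2, 0 °C to rt
Reagents that add atoms: none
Why: At 110 °C 7 undergoes retro-hetero-Diels–Alder cleavage to acetylketene 8, which the electron-rich double bond of 6 captures in the known [4+2] mode of acylketenes with ketene acetals: the nucleophilic carbon (future C6) bonds to the ketene carbon (future C7) and the acetyl oxygen to the acetal carbon (future C5). Acid then removes the tert-butyl and silyl groups and the orthoester carbon collapses to the lactone carbonyl. Any ring-opened form of 9 is funnelled to the same pyranone by the anhydride, as in the standard closure of tert-butyl 3,5-dioxoalkanoates.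

Step 6
Reactants: 11 methyl (E)-3-(4-methoxyphenyl)prop-2-enoate (methyl 4-methoxycinnamate)
Product: 12 (E)-N-methoxy-3-(4-methoxyphenyl)-N-methylprop-2-enamide
Conditions: MeNH(OMe)·HCl (1.5 equiv), iPrMgCl (3 equiv), THF, −20 to 0 °C; dilute HCl
Reagents that add atoms: N,O-dimethylhydroxylamine hydrochloride, CNOC.Cl
Why: Aminolysis of the ester by the chloromagnesium amide made in situ gives the Weinreb amide with the E double bond retained. The amide is preferred to 11 as acyl donor because its tetrahedral chelate lasts until the quench, so neither a third equivalent of base nor an excess of the valuable nucleophile is needed.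

Step 7
Reactants: 10 3-[5,7-dimethoxy-2-(4-methoxyphenyl)-4-oxochromen-8-yl]-4-hydroxy-6-methylpyran-2-one; 12 (E)-N-methoxy-3-(4-methoxyphenyl)-N-methylprop-2-enamide
Product: 14 3-[5,7-dimethoxy-2-(4-methoxyphenyl)-4-oxochromen-8-yl]-4-hydroxy-6-[(E)-4-(4-methoxyphenyl)-2-oxobut-3-enyl]pyran-2-one, via dilithio dianion 13 (not isolated)
Conditions: LiN(iPr)2 (2.2 equiv), THF–DMPU, −78 to −30 °C; 12 (1.1 equiv), −78 to 0 °C; 1 M HCl
Reagents that add atoms: none
Why: Two equivalents of LiN(iPr)2 remove the 4-OH proton and then one proton of the 6-methyl group, the known dianion chemistry of 4-hydroxy-6-methylpyran-2-ones, and the terminal carbanion of 13 (future C4a) attacks the amide carbonyl (future C4) in a Weinreb ketone synthesis. Hard lithium carbanions add 1,2 to unsaturated Weinreb amides, helped here by the donor 4-methoxyphenyl group. Base is limited to two equivalents and the mixture is aged at −30 °C, so that any kinetic metallation at C3'' of the flavone drains into the better stabilised dienolate.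

Step 8
Reactants: 14 3-[5,7-dimethoxy-2-(4-methoxyphenyl)-4-oxochromen-8-yl]-4-hydroxy-6-[(E)-4-(4-methoxyphenyl)-2-oxobut-3-enyl]pyran-2-one
Product: 16 (E)-1-{3-[5,7-dimethoxy-2-(4-methoxyphenyl)-4-oxochromen-8-yl]-2,4,6-trihydroxyphenyl}-3-(4-methoxyphenyl)prop-2-en-1-one, via triketo methyl ester 15 (not isolated)
Conditions: Mg(OMe)2 (8 equiv), MeOH–THF, 65 °C, argon; cold 1 M HCl, product used without delay
Reagents that add atoms: none
Why: Methoxide from the magnesium alkoxide opens the lactone of 14 at the C5 carbonyl to the magnesium-chelated triketo ester 15; the doubly activated C4a methylene between the C4 and C8a ketones is deprotonated, its carbanion adds to the C5 ester carbonyl, methoxide leaves, and threefold enolisation aromatises the new ring to the phloroglucinol of 16. The closest known reaction type is the Mg(OMe)2-mediated Claisen (Dieckmann-type) cyclisation of 3,5,7-triketo esters and of 6-(2-oxoalkyl)-4-hydroxypyran-2-ones to acylphloroglucinols. The one ring that closes (C4a, C5, C6, C7, C8, C8a) forms by a 6-exo-trig acyl substitution, a mode open to the enolate in either of its enol geometries. No stereocentre is created: the C6 methine of 15 becomes planar on aromatisation and the new biaryl axis is racemic. The step needs Claisen closure to win over the aldol alternative (C6 onto the C4 ketone), relactonisation, conjugate addition to the enone and retro-Claisen cleavage of the chain. The substrate itself disarms the aldol mode, because C6 already bears unit 2, so its attack on C4 would build a quaternary carbon beside a di-ortho-substituted aryl group and give a ring that cannot aromatise, which keeps that path reversible. Relactonisation and addition of methoxide or of the C8a enol oxygen to the enone are likewise reversible, whereas magnesium holds the tricarbonyl array in the folded chelate that brings C4a to C5, and the aromatic magnesium phenolate is the thermodynamic sink. The electron-rich 4-methoxystyryl terminus lowers the electrophilicity of C2 and C4 and so protects the chain during the heating.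

Step 9
Reactants: 16 (E)-1-{3-[5,7-dimethoxy-2-(4-methoxyphenyl)-4-oxochromen-8-yl]-2,4,6-trihydroxyphenyl}-3-(4-methoxyphenyl)prop-2-en-1-one
Product: 18 6-[5,7-dimethoxy-2-(4-methoxyphenyl)-4-oxochromen-8-yl]-5,7-dihydroxy-2-(4-methoxyphenyl)chromen-4-one, via flavanone 17 (not isolated)
Conditions: I2 (10 mol %), DMSO, 120 °C
Reagents that add atoms: none
Why: The C8a hydroxyl of 16 adds to C2 of the enone (6-endo-trig oxa-Michael) to give flavanone 17, which iodine converts through its C3 iodide into the flavone while DMSO reoxidises HI; this is the established I2/DMSO oxidative cyclisation of 2'-hydroxychalcones. Closure through the C8a oxygen and not the C5 oxygen is expected because the C5 hydroxyl is wedged between the acyl group and the orthogonal unit 2, holds the stronger, buttressed hydrogen bond to C4=O, and thereby turns the enone towards the open C8a hydroxyl. The C2 stereocentre of 17 is transient and is erased by the dehydrogenation.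

Step 10
Reactants: 18 6-[5,7-dimethoxy-2-(4-methoxyphenyl)-4-oxochromen-8-yl]-5,7-dihydroxy-2-(4-methoxyphenyl)chromen-4-one
Product: 19 5,7-dihydroxy-6-[5-hydroxy-7-methoxy-2-(4-methoxyphenyl)-4-oxochromen-8-yl]-2-(4-methoxyphenyl)chromen-4-one
Conditions: BCl3 (6 equiv), CH2Cl2, −78 to 0 °C; then aq. HCl–MeOH
Reagents that add atoms: none
Why: BCl3 binds the C4'' carbonyl and the peri 5''-methoxy oxygen in a six-membered chelate and chloride removes the methyl group by SN2 attack, the standard selective 5-O-demethylation of flavones. The 7''-, 4'- and 4'''-methyl ethers lack such a chelate and should stay intact at or below 0 °C. The extra equivalents only cover the two free phenols, whose borates are hydrolysed on work-up.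

## Compound list

1 | acacetin, 5,7-dihydroxy-2-(4-methoxyphenyl)chromen-4-one | COc1ccc(-c2cc(=O)c3c(O)cc(O)cc3o2)cc1 | starting material
2 | 5,7-dimethoxy-2-(4-methoxyphenyl)chromen-4-one | COc1ccc(-c2cc(=O)c3c(OC)cc(OC)cc3o2)cc1 | intermediate
3 | 8-iodo-5,7-dimethoxy-2-(4-methoxyphenyl)chromen-4-one | COc1ccc(-c2cc(=O)c3c(OC)cc(OC)c(I)c3o2)cc1 | intermediate
4 | (2-tert-butoxy-2-oxoethyl)zinc chloride, ClZnCH2CO2tBu | CC(C)(C)OC(=O)C[Zn]Cl | starting material
5 | tert-butyl 2-[5,7-dimethoxy-2-(4-methoxyphenyl)-4-oxochromen-8-yl]acetate | COc1ccc(-c2cc(=O)c3c(OC)cc(OC)c(CC(=O)OC(C)(C)C)c3o2)cc1 | intermediate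
6 | 8-[2-tert-butoxy-2-(trimethylsilyloxy)ethenyl]-5,7-dimethoxy-2-(4-methoxyphenyl)chromen-4-one (geometry not defined) | COc1ccc(-c2cc(=O)c3c(OC)cc(OC)c(C=C(OC(C)(C)C)O[Si](C)(C)C)c3o2)cc1 | intermediate
7 | 2,2,6-trimethyl-1,3-dioxin-4-one | CC1=CC(=O)OC(C)(C)O1 | starting material
8 | acetylketene (3-oxobut-1-en-1-one) | CC(=O)C=C=O | intermediate
9 | 2-tert-butoxy-3-[5,7-dimethoxy-2-(4-methoxyphenyl)-4-oxochromen-8-yl]-6-methyl-2-(trimethylsilyloxy)-2,3-dihydropyran-4-one (mixture of diastereomers) | COc1ccc(-c2cc(=O)c3c(OC)cc(OC)c(C4C(=O)C=C(C)OC4(OC(C)(C)C)O[Si](C)(C)C)c3o2)cc1 | intermediate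
10 | 3-[5,7-dimethoxy-2-(4-methoxyphenyl)-4-oxochromen-8-yl]-4-hydroxy-6-methylpyran-2-one | COc1ccc(-c2cc(=O)c3c(OC)cc(OC)c(-c4c(O)cc(C)oc4=O)c3o2)cc1 | intermediate
11 | methyl (E)-3-(4-methoxyphenyl)prop-2-enoate | COc1ccc(/C=C/C(=O)OC)cc1 | starting material
12 | (E)-N-methoxy-3-(4-methoxyphenyl)-N-methylprop-2-enamide | COc1ccc(/C=C/C(=O)N(C)OC)cc1 | intermediate
13 | dilithio dianion of 10 (4-oxide and 6-methylide) | [Li+].[Li+].[CH2-]c1cc([O-])c(-c2c(OC)cc(OC)c3c(=O)cc(-c4ccc(OC)cc4)oc23)c(=O)o1 | intermediate
14 | 3-[5,7-dimethoxy-2-(4-methoxyphenyl)-4-oxochromen-8-yl]-4-hydroxy-6-[(E)-4-(4-methoxyphenyl)-2-oxobut-3-enyl]pyran-2-one | COc1ccc(/C=C/C(=O)Cc2cc(O)c(-c3c(OC)cc(OC)c4c(=O)cc(-c5ccc(OC)cc5)oc34)c(=O)o2)cc1 | intermediate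
15 | methyl (E)-2-[5,7-dimethoxy-2-(4-methoxyphenyl)-4-oxochromen-8-yl]-9-(4-methoxyphenyl)-3,5,7-trioxonon-8-enoate (C2 racemic, enolisable) | COC(=O)C(C(=O)CC(=O)CC(=O)/C=C/c1ccc(OC)cc1)c1c(OC)cc(OC)c2c(=O)cc(-c3ccc(OC)cc3)oc12 | intermediate
16 | (E)-1-{3-[5,7-dimethoxy-2-(4-methoxyphenyl)-4-oxochromen-8-yl]-2,4,6-trihydroxyphenyl}-3-(4-methoxyphenyl)prop-2-en-1-one | COc1ccc(/C=C/C(=O)c2c(O)cc(O)c(-c3c(OC)cc(OC)c4c(=O)cc(-c5ccc(OC)cc5)oc34)c2O)cc1 | intermediate
17 | 6-[5,7-dimethoxy-2-(4-methoxyphenyl)-4-oxochromen-8-yl]-5,7-dihydroxy-2-(4-methoxyphenyl)-2,3-dihydrochromen-4-one (racemic at C2) | COc1ccc(C2CC(=O)c3c(O)c(-c4c(OC)cc(OC)c5c(=O)cc(-c6ccc(OC)cc6)oc45)c(O)cc3O2)cc1 | intermediate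
18 | 6-[5,7-dimethoxy-2-(4-methoxyphenyl)-4-oxochromen-8-yl]-5,7-dihydroxy-2-(4-methoxyphenyl)chromen-4-one | COc1ccc(-c2cc(=O)c3c(O)c(-c4c(OC)cc(OC)c5c(=O)cc(-c6ccc(OC)cc6)oc45)c(O)cc3o2)cc1 | intermediate
19 | 5,7-dihydroxy-6-[5-hydroxy-7-methoxy-2-(4-methoxyphenyl)-4-oxochromen-8-yl]-2-(4-methoxyphenyl)chromen-4-one | COc1ccc(-c2cc(=O)c3c(O)c(-c4c(OC)cc(O)c5c(=O)cc(-c6ccc(OC)cc6)oc45)c(O)cc3o2)cc1 | target

## Step count and least certain steps

Total step count: 10. Longest linear sequence: 9 steps (steps 1 to 5 and 7 to 10). Step 6 is a one-step side branch.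

**Step 8 (key step).**

- *Risk.* The most likely failure is slow methanolysis of the lactone. Its carbonyl is shielded by the neighbouring unit 2 and deactivated by the pyranone oxyanion.
  - On the long heating then required, conjugate addition to the enone and retro-Claisen loss of the cinnamoyl end would erode the chain.
  - An aldol closure followed by loss of the ester carbon is a further possibility.
- *Fallback.* The ring-forming Claisen closure is separated from the enone.
  - Setting out from 10, dianion 13 is acylated with N-methoxy-N-methylacetamide to give 3-[5,7-dimethoxy-2-(4-methoxyphenyl)-4-oxochromen-8-yl]-4-hydroxy-6-(2-oxopropyl)pyran-2-one F1.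
  - This saturated methyl ketone tolerates forcing treatment with Mg(OMe)2. It is the closest analogue of the known acetonylpyranone cyclisations, and it should give 1-{3-[5,7-dimethoxy-2-(4-methoxyphenyl)-4-oxochromen-8-yl]-2,4,6-trihydroxyphenyl}ethanone F2.
  - Claisen–Schmidt condensation of F2 with 4-methoxybenzaldehyde (KOH, aqueous ethanol, rt) then installs C2, C3 and ring B and rejoins the route at 16.

**Step 9.**

- *Risk.* Closure may occur in part through the hindered hydroxyl next to the biaryl bond, which would move the interflavone bond from C6 to C8.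
  - The bias is only steric and hydrogen-bond based, and ring opening and reclosure of the flavanone stage are reversible at 120 °C.
  - Nuclear iodination at the free C8 position is a lesser concern.
- *Fallback.* The wrong oxygen is blocked before closure.
  - Setting out from 16, methoxymethyl chloride and iPr2NEt should etherify the two accessible hydroxyls and leave the chelated, hindered one. The product is (E)-1-{3-[5,7-dimethoxy-2-(4-methoxyphenyl)-4-oxochromen-8-yl]-2-hydroxy-4,6-bis(methoxymethoxy)phenyl}-3-(4-methoxyphenyl)prop-2-en-1-one F3.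
  - MeI with Cs2CO3 in DMF caps the remaining hydroxyl to give the 2-methoxy-4,6-bis(methoxymethoxy) chalcone F4.
  - HCl in methanol removes both acetals to give the 4,6-dihydroxy-2-methoxy chalcone F5, and any ring-closed form of it is equally usable.
  - I2 in DMSO can now close only through the oxygen on C8a. It gives 6-[5,7-dimethoxy-2-(4-methoxyphenyl)-4-oxochromen-8-yl]-7-hydroxy-5-methoxy-2-(4-methoxyphenyl)chromen-4-one F6.
  - Both peri methyl ethers of F6 are chelated, so BCl3 cleaves both, and the sequence rejoins the route at 19.

**Step 7.**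

- *Risk.* Three problems are possible: competing metallation at C3'' of the flavone by LiN(iPr)2, poor solubility of the dilithio salt at low temperature, and conjugate instead of carbonyl addition to 12.
- *Fallback.* The dianion is replaced by a monoanion that a weaker base can generate.
  - Setting out from 10, methoxymethyl chloride and iPr2NEt give 3-[5,7-dimethoxy-2-(4-methoxyphenyl)-4-oxochromen-8-yl]-4-(methoxymethoxy)-6-methylpyran-2-one F7.
  - LiN(SiMe3)2 at −78 °C deprotonates its vinylogous methyl group, C3 of the pyranone being blocked by the aryl group. Addition to 12 then gives 3-[5,7-dimethoxy-2-(4-methoxyphenyl)-4-oxochromen-8-yl]-4-(methoxymethoxy)-6-[(E)-4-(4-methoxyphenyl)-2-oxobut-3-enyl]pyran-2-one F8.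
  - HCl in methanol removes the acetal and rejoins the route at 14.

**Step 5.**

- *Risk.* Dimerisation of 8 may outrun its capture by the hindered 6. Adventitious water may hydrolyse 6. Decarboxylation may follow loss of the tert-butyl group before the lactone has closed.
- *Fallback.* The polarity is inverted and the aryl-bearing piece is made the electrophile.
  - Setting out from 5, LiN(SiMe3)2 and di-tert-butyl dicarbonate give di-tert-butyl 2-[5,7-dimethoxy-2-(4-methoxyphenyl)-4-oxochromen-8-yl]propanedioate F9.
  - CF3CO2H gives 2-[5,7-dimethoxy-2-(4-methoxyphenyl)-4-oxochromen-8-yl]propanedioic acid F10.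
  - Oxalyl chloride in warm toluene gives the (chlorocarbonyl)arylketene 2-[5,7-dimethoxy-2-(4-methoxyphenyl)-4-oxochromen-8-yl]-3-oxoprop-2-enoyl chloride F11.
  - F11 condenses with 2-(trimethylsilyloxy)propene by C-acylation followed by addition of the enol oxygen to the ketene. This pyranone synthesis is known for di-ortho-substituted aryl groups, and it rejoins the route at 10.

**Step 3.**

- *Risk.* Oxidative addition and reductive elimination may be sluggish at the electron-rich, di-ortho-substituted C8''. Hydrodeiodination and consumption of the zinc reagent would then take over.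
- *Fallback.* The side chain is delivered from oxygen by a sigmatropic shift instead of from a halide.
  - Setting out from 1, allyl bromide and K2CO3 in acetone alkylate the non-chelated hydroxyl to give 5-hydroxy-2-(4-methoxyphenyl)-7-(prop-2-enyloxy)chromen-4-one F12.
  - Aromatic Claisen rearrangement in N,N-diethylaniline at about 200 °C moves the allyl group to C8, giving 5,7-dihydroxy-2-(4-methoxyphenyl)-8-(prop-2-enyl)chromen-4-one F13.
  - Me2SO4 and K2CO3 give 5,7-dimethoxy-2-(4-methoxyphenyl)-8-(prop-2-enyl)chromen-4-one F14.
  - Lemieux–Johnson cleavage (OsO4 cat., NaIO4) gives 2-[5,7-dimethoxy-2-(4-methoxyphenyl)-4-oxochromen-8-yl]acetaldehyde F15.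
  - Pinnick oxidation (NaClO2, NaH2PO4, 2-methylbut-2-ene) gives 2-[5,7-dimethoxy-2-(4-methoxyphenyl)-4-oxochromen-8-yl]acetic acid F16.
  - tert-Butyl 2,2,2-trichloroacetimidate esterifies F16 and rejoins the route at 5.

## Further compounds

F1 | step 8 | 3-[5,7-dimethoxy-2-(4-methoxyphenyl)-4-oxochromen-8-yl]-4-hydroxy-6-(2-oxopropyl)pyran-2-one | CC(=O)Cc1cc(O)c(-c2c(OC)cc(OC)c3c(=O)cc(-c4ccc(OC)cc4)oc23)c(=O)o1
F2 | step 8 | 1-{3-[5,7-dimethoxy-2-(4-methoxyphenyl)-4-oxochromen-8-yl]-2,4,6-trihydroxyphenyl}ethanone | CC(=O)c1c(O)cc(O)c(-c2c(OC)cc(OC)c3c(=O)cc(-c4ccc(OC)cc4)oc23)c1O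
F3 | step 9 | (E)-1-{3-[5,7-dimethoxy-2-(4-methoxyphenyl)-4-oxochromen-8-yl]-2-hydroxy-4,6-bis(methoxymethoxy)phenyl}-3-(4-methoxyphenyl)prop-2-en-1-one | COCOc1cc(OCOC)c(C(=O)/C=C/c2ccc(OC)cc2)c(O)c1-c1c(OC)cc(OC)c2c(=O)cc(-c3ccc(OC)cc3)oc12
F4 | step 9 | (E)-1-{3-[5,7-dimethoxy-2-(4-methoxyphenyl)-4-oxochromen-8-yl]-2-methoxy-4,6-bis(methoxymethoxy)phenyl}-3-(4-methoxyphenyl)prop-2-en-1-one | COCOc1cc(OCOC)c(C(=O)/C=C/c2ccc(OC)cc2)c(OC)c1-c1c(OC)cc(OC)c2c(=O)cc(-c3ccc(OC)cc3)oc12
F5 | step 9 | (E)-1-{3-[5,7-dimethoxy-2-(4-methoxyphenyl)-4-oxochromen-8-yl]-4,6-dihydroxy-2-methoxyphenyl}-3-(4-methoxyphenyl)prop-2-en-1-one | COc1ccc(/C=C/C(=O)c2c(O)cc(O)c(-c3c(OC)cc(OC)c4c(=O)cc(-c5ccc(OC)cc5)oc34)c2OC)cc1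
F6 | step 9 | 6-[5,7-dimethoxy-2-(4-methoxyphenyl)-4-oxochromen-8-yl]-7-hydroxy-5-methoxy-2-(4-methoxyphenyl)chromen-4-one | COc1ccc(-c2cc(=O)c3c(OC)c(-c4c(OC)cc(OC)c5c(=O)cc(-c6ccc(OC)cc6)oc45)c(O)cc3o2)cc1
F7 | step 7 | 3-[5,7-dimethoxy-2-(4-methoxyphenyl)-4-oxochromen-8-yl]-4-(methoxymethoxy)-6-methylpyran-2-one | COCOc1cc(C)oc(=O)c1-c1c(OC)cc(OC)c2c(=O)cc(-c3ccc(OC)cc3)oc12
F8 | step 7 | 3-[5,7-dimethoxy-2-(4-methoxyphenyl)-4-oxochromen-8-yl]-4-(methoxymethoxy)-6-[(E)-4-(4-methoxyphenyl)-2-oxobut-3-enyl]pyran-2-one | COCOc1cc(CC(=O)/C=C/c2ccc(OC)cc2)oc(=O)c1-c1c(OC)cc(OC)c2c(=O)cc(-c3ccc(OC)cc3)oc12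
F9 | step 5 | di-tert-butyl 2-[5,7-dimethoxy-2-(4-methoxyphenyl)-4-oxochromen-8-yl]propanedioate | COc1ccc(-c2cc(=O)c3c(OC)cc(OC)c(C(C(=O)OC(C)(C)C)C(=O)OC(C)(C)C)c3o2)cc1
F10 | step 5 | 2-[5,7-dimethoxy-2-(4-methoxyphenyl)-4-oxochromen-8-yl]propanedioic acid | COc1ccc(-c2cc(=O)c3c(OC)cc(OC)c(C(C(=O)O)C(=O)O)c3o2)cc1
F11 | step 5 | 2-[5,7-dimethoxy-2-(4-methoxyphenyl)-4-oxochromen-8-yl]-3-oxoprop-2-enoyl chloride | COc1ccc(-c2cc(=O)c3c(OC)cc(OC)c(C(=C=O)C(=O)Cl)c3o2)cc1
F12 | step 3 | 5-hydroxy-2-(4-methoxyphenyl)-7-(prop-2-enyloxy)chromen-4-one | C=CCOc1cc(O)c2c(=O)cc(-c3ccc(OC)cc3)oc2c1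
F13 | step 3 | 5,7-dihydroxy-2-(4-methoxyphenyl)-8-(prop-2-enyl)chromen-4-one | C=CCc1c(O)cc(O)c2c(=O)cc(-c3ccc(OC)cc3)oc12
F14 | step 3 | 5,7-dimethoxy-2-(4-methoxyphenyl)-8-(prop-2-enyl)chromen-4-one | C=CCc1c(OC)cc(OC)c2c(=O)cc(-c3ccc(OC)cc3)oc12
F15 | step 3 | 2-[5,7-dimethoxy-2-(4-methoxyphenyl)-4-oxochromen-8-yl]acetaldehyde | O=CCc1c(OC)cc(OC)c2c(=O)cc(-c3ccc(OC)cc3)oc12
F16 | step 3 | 2-[5,7-dimethoxy-2-(4-methoxyphenyl)-4-oxochromen-8-yl]acetic acid | OC(=O)Cc1c(OC)cc(OC)c2c(=O)cc(-c3ccc(OC)cc3)oc12
A1 | alternative 1 | 3-ethoxycyclobut-2-en-1-one | CCOC1=CC(=O)C1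
A2 | alternative 1 | {[2,6-bis(benzyloxy)-4-(methoxymethoxy)phenyl]ethynyloxy}triisopropylsilane | COCOc1cc(OCc2ccccc2)c(C#CO[Si](C(C)C)(C(C)C)C(C)C)c(OCc2ccccc2)c1
A3 | alternative 1 | 2-[2,6-bis(benzyloxy)-4-(methoxymethoxy)phenyl]-5-ethoxy-3-(triisopropylsilyloxy)phenol | CCOc1cc(O)c(-c2c(OCc3ccccc3)cc(OCOC)cc2OCc2ccccc2)c(O[Si](C(C)C)(C(C)C)C(C)C)c1
A4 | alternative 2 | 5,7-bis(benzyloxy)-6-(5,7-dimethoxy-4-oxochromen-8-yl)chromen-4-one | O=c1ccoc2cc(OCc3ccccc3)c(-c3c(OC)cc(OC)c4c(=O)ccoc34)c(OCc3ccccc3)c12
A5 | alternative 2 | 4-methoxyphenylboronic acid | COc1ccc(B(O)O)cc1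
A6 | alternative 2 | 5,7-bis(benzyloxy)-6-[5,7-dimethoxy-2-(4-methoxyphenyl)-4-oxochromen-8-yl]-2-(4-methoxyphenyl)chromen-4-one | COc1ccc(-c2cc(=O)c3c(OCc4ccccc4)c(-c4c(OC)cc(OC)c5c(=O)cc(-c6ccc(OC)cc6)oc45)c(OCc4ccccc4)cc3o2)cc1
A7 | alternative 3 | 5,7-dimethoxy-2-(4-methoxyphenyl)-8-[4-oxo-2-(triisopropylsilyloxy)cyclobut-1-enyl]chromen-4-one | O=C1CC(O[Si](C(C)C)(C(C)C)C(C)C)=C1c1c(OC)cc(OC)c2c(=O)cc(-c3ccc(OC)cc3)oc12
A8 | alternative 3 | ethoxyacetylene | CCOC#C
A9 | alternative 3 | 8-[2-ethoxy-4-hydroxy-6-(triisopropylsilyloxy)phenyl]-5,7-dimethoxy-2-(4-methoxyphenyl)chromen-4-one | CCOc1cc(O)cc(O[Si](C(C)C)(C(C)C)C(C)C)c1-c1c(OC)cc(OC)c2c(=O)cc(-c3ccc(OC)cc3)oc12
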